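The bond between C1 of the geranyl chain and C5' of ring B is disconnected, and the flavan core with both stereocentres is bought as (+)-catechin. In one flask, iridium-catalysed C–H borylation and palladium-catalysed allyl–aryl coupling with geranyl methyl carbonate replace H at C5' by the intact (E)-geranyl group. The step exploits the ring-B catechol: bridged as a five-membered silylene, O4' is pinned back and activates the neighbouring C5'–H, whereas C6–H and C8–H of ring A and C2'–H are flanked on both sides and C6'–H adjoins the branched C2. The precursor is catechin carrying three TBS ethers and the catechol silylene.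

Key step: step 6

Assumption: (+)-catechin, (2R,3S), sold as the hydrate and dried before use, serves as chiral-pool source of C2 and C3, which no later step touches; primed locants refer to ring B, and TBS is tert-butyldimethylsilyl.

Step 1
Reactants: 1 (+)-catechin
Product: 2 3',4'-O-diphenylmethylene-(+)-catechin
Conditions: Ph2CCl2 (1.3 equiv), K2CO3 (3 equiv), MeCN, rt, argon
Reagents that add atoms: dichlorodiphenylmethane, ClC(Cl)(c1ccccc1)c1ccccc1
Why: Catechol-selective ketalisation by double O-alkylation with the gem-dichloride, in which only the vicinal O3'/O4' pair of ring B can close the five-membered 1,3-benzodioxole while mono-adducts at O5, O7 or O3 fall back to the free hydroxyl on aqueous work-up, so C2 (R) and C3 (S) are carried over unchanged.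

Step 2
Reactants: 2 3',4'-O-diphenylmethylene-(+)-catechin
Product: 3 3,5,7-tris-O-TBS-3',4'-O-diphenylmethylene-catechin
Conditions: TBSCl (4.5 equiv), imidazole (9 equiv), DMAP (cat.), DMF, 45 °C
Reagents that add atoms: tert-butyldimethylsilyl chloride, CC(C)(C)[Si](C)(C)Cl
Why: Imidazole-promoted silyl ether formation caps the two ring-A phenols and the secondary 3-OH, which removes acidic O–H bonds and nucleophilic phenoxides from the later metal-catalysed steps and walls off C6–H and C8–H with bulky OTBS groups.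

Step 3
Reactants: 3 3,5,7-tris-O-TBS-3',4'-O-diphenylmethylene-catechin
Product: 4 3,5,7-tris-O-TBS-(+)-catechin with free 3',4'-catechol
Conditions: H2 (1 atm), Pd(OH)2/C, EtOAc/THF, rt
Reagents that add atoms: none
Why: Catalytic hydrogenolysis of the doubly benzylic diphenylmethylene ketal frees the catechol at a stage where no alkene is present, and the TBS ethers and the C2–O1 bond survive neutral hydrogenation in an aprotic solvent.

Step 4
Reactants: 4 3,5,7-tris-O-TBS-(+)-catechin
Product: 5 3,5,7-tris-O-TBS-3',4'-O-(di-tert-butylsilylene)catechin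
Conditions: t-Bu2Si(OTf)2 (1.1 equiv), 2,6-lutidine (3 equiv), CH2Cl2, 0 °C, argon
Reagents that add atoms: di-tert-butylsilyl bis(trifluoromethanesulfonate), CC(C)(C)[Si](OS(=O)(=O)C(F)(F)F)(OS(=O)(=O)C(F)(F)F)C(C)(C)C
Why: Cyclic silylene formation, in which the first Si–O bond is followed by fast intramolecular closure onto the neighbouring phenol to give a 2,2-di-tert-butyl-1,3,2-benzodioxasilole, a fluoride-labile group that pins O3' and O4' back as a methylenedioxy bridge would.

Step 5
Reactants: 6 geraniol
Product: 7 geranyl methyl carbonate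
Conditions: ClCO2Me (1.3 equiv), pyridine (2 equiv), CH2Cl2, 0 °C
Reagents that add atoms: methyl chloroformate, COC(=O)Cl
Why: O-Acylation of the primary allylic alcohol with a chloroformate leaves the E-trisubstituted alkene untouched and installs a leaving group that releases CO2 and methoxide on ionisation.

Step 6
Reactants: 5 3,5,7-tris-O-TBS-3',4'-O-(di-tert-butylsilylene)catechin; 7 geranyl methyl carbonate
Product: 9 3,5,7-tris-O-TBS-3',4'-O-(di-tert-butylsilylene) derivative of the target, via 5'-pinacolboronate 8 (not isolated)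
Conditions: [Ir(OMe)(cod)]2 (2.5 mol %), 3,4,7,8-tetramethyl-1,10-phenanthroline (5 mol %), B2pin2 (1.0 equiv), THF, 80 °C; volatiles removed in vacuo; then 7 (1.5 equiv), Pd2(dba)3 (2.5 mol %), PPh3 (12 mol %), THF, 60 °C, no base
Reagents that add atoms: none
Why: A trivalent iridium tris(boryl) complex cleaves the C5'–H bond and reductive elimination gives arylboronate 8; after removal of HBpin, zerovalent palladium ionises carbonate 7 with loss of CO2 to an (η3-geranyl) divalent palladium methoxide, whose Pd–OMe group takes up boron so that the aryl group is transferred without added base, and reductive elimination forms the C5'–CH2 bond. The closest known reaction types are the iridium-catalysed C–H borylation of 1,3-benzodioxoles (Miyaura–Hartwig type), which goes ortho to the ring oxygen, run in one pot with a Suzuki–Miyaura allyl–aryl coupling of an allylic carbonate under neutral conditions. No ring is closed and no stereocentre is formed, and C2 and C3 are spectators. Site selectivity is needed and the substrate secures it: C6–H, C8–H and C2'–H are each flanked by two substituents, C6'–H lies next to the branched C2, and only C5'–H lies next to the pinned-back, acidifying O4' of the silylene ring. Linear selectivity and E geometry are also needed: the aryl group goes to the unsubstituted CH2 terminus of the π-allyl ligand, and syn–anti exchange would require palladium on the tertiary C3 of the chain, which should be slow compared with coupling. The silyl ethers should survive because neither free base nor fluoride is present.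

Step 7
Reactants: 9 3,5,7-tris-O-TBS-3',4'-O-(di-tert-butylsilylene) derivative of the target
Product: 10 (2R,3S)-2-[3-[(2E)-3,7-dimethylocta-2,6-dien-1-yl]-4,5-dihydroxyphenyl]chromane-3,5,7-triol
Conditions: TBAF (6 equiv), AcOH (6 equiv), degassed THF, 0 °C to rt, argon; work-up at pH 5
Reagents that add atoms: none
Why: Fluoride-mediated desilylation cleaves all five Si–O bonds in one operation, the acetic acid buffer keeps the phenols protonated so that the catechol is not oxidised and ring C is not opened at C2, and the geranyl chain never meets a strong acid.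

Compound list
1 | (+)-catechin, (2R,3S)-2-(3,4-dihydroxyphenyl)chromane-3,5,7-triol | Oc1ccc([C@H]2Oc3cc(O)cc(O)c3C[C@@H]2O)cc1O | starting material
2 | 3',4'-O-diphenylmethylene-(+)-catechin, (2R,3S)-2-(2,2-diphenyl-1,3-benzodioxol-5-yl)chromane-3,5,7-triol | C1(c2ccccc2)(c2ccccc2)Oc2ccc([C@H]3Oc4cc(O)cc(O)c4C[C@@H]3O)cc2O1 | intermediate
3 | (2R,3S)-3,5,7-tris-O-TBS-3',4'-O-diphenylmethylene-catechin | C1(c2ccccc2)(c2ccccc2)Oc2ccc([C@H]3Oc4cc(O[Si](C)(C)C(C)(C)C)cc(O[Si](C)(C)C(C)(C)C)c4C[C@@H]3O[Si](C)(C)C(C)(C)C)cc2O1 | intermediate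
4 | (2R,3S)-3,5,7-tris-O-TBS-catechin, free 3',4'-catechol | Oc1ccc([C@H]2Oc3cc(O[Si](C)(C)C(C)(C)C)cc(O[Si](C)(C)C(C)(C)C)c3C[C@@H]2O[Si](C)(C)C(C)(C)C)cc1O | intermediate
5 | (2R,3S)-3,5,7-tris-O-TBS-3',4'-O-(di-tert-butylsilylene)catechin | CC(C)(C)[Si]1(C(C)(C)C)Oc2ccc([C@H]3Oc4cc(O[Si](C)(C)C(C)(C)C)cc(O[Si](C)(C)C(C)(C)C)c4C[C@@H]3O[Si](C)(C)C(C)(C)C)cc2O1 | intermediate
6 | geraniol, (2E)-3,7-dimethylocta-2,6-dien-1-ol | CC(C)=CCC/C(C)=C/CO | starting material
7 | geranyl methyl carbonate, (2E)-3,7-dimethylocta-2,6-dien-1-yl methyl carbonate | CC(C)=CCC/C(C)=C/COC(=O)OC | intermediate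
8 | (2R,3S)-5'-(4,4,5,5-tetramethyl-1,3,2-dioxaborolan-2-yl)-3,5,7-tris-O-TBS-3',4'-O-(di-tert-butylsilylene)catechin | CC(C)(C)[Si]1(C(C)(C)C)Oc2c(B3OC(C)(C)C(C)(C)O3)cc([C@H]3Oc4cc(O[Si](C)(C)C(C)(C)C)cc(O[Si](C)(C)C(C)(C)C)c4C[C@@H]3O[Si](C)(C)C(C)(C)C)cc2O1 | intermediate
9 | (2R,3S)-3,5,7-tris-O-TBS-3',4'-O-(di-tert-butylsilylene) derivative of the target | CC(C)=CCC/C(C)=C/Cc1cc([C@H]2Oc3cc(O[Si](C)(C)C(C)(C)C)cc(O[Si](C)(C)C(C)(C)C)c3C[C@@H]2O[Si](C)(C)C(C)(C)C)cc2O[Si](C(C)(C)C)(C(C)(C)C)Oc12 | intermediate
10 | (2R,3S)-2-[3-[(2E)-3,7-dimethylocta-2,6-dien-1-yl]-4,5-dihydroxyphenyl]chromane-3,5,7-triol | CC(C)=CCC/C(C)=C/Cc1cc([C@H]2Oc3cc(O)cc(O)c3C[C@@H]2O)cc(O)c1O | target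

Total step count: 7. Longest linear sequence: 6 (steps 1, 2, 3, 4, 6, 7 from (+)-catechin; step 5 is a one-step side branch).

Steps most likely to fail

Step 6. The borylation may go to C6'–H or stall if the silylene oxygen activates its neighbour less than a dioxole oxygen does. In the palladium stage, methoxide may capture the π-allyl before transmetalation, or syn–anti exchange may erode the E geometry. The fallback uses directed ortho-metalation and copper-mediated allylation, both known chemistry, and sets out from 4. MOMCl and i-Pr2NEt in CH2Cl2 should give (2R,3S)-3',4'-bis-O-(methoxymethyl)-3,5,7-tris-O-TBS-catechin F1. n-BuLi and TMEDA in THF at −20 °C should lithiate C5', the only position ortho to a chelating OMOM group and open on its other side. Transmetalation with CuBr·SMe2 and SN2 alkylation with geranyl bromide should give the (2R,3S)-3',4'-bis-O-(methoxymethyl)-3,5,7-tris-O-TBS derivative F2 of the target. TBAF buffered with AcOH should give the (2R,3S)-3',4'-bis-O-(methoxymethyl) derivative F3 of the target. Catalytic TsOH in MeOH at rt should then remove the two acetals, and the fallback comes back to the route at 10.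

Step 4. Intermolecular silylation between two catechols may compete with ring closure, and the strained five-membered silylene may open hydrolytically on silica. The fallback drops the silylene and sets out from 3, whose diphenylmethylene ketal is itself a 1,3-benzodioxole. Iridium-catalysed borylation under the conditions of step 6 should give (2R,3S)-5'-(pinacolboryl)-3',4'-O-diphenylmethylene-3,5,7-tris-O-TBS-catechin F4. Hydrogenolysis over Pd(OH)2/C, before any alkene is present, should give (2R,3S)-5'-(pinacolboryl)-3,5,7-tris-O-TBS-catechin F5. TBSCl and imidazole should give (2R,3S)-5'-(pinacolboryl)-3,5,7,3',4'-pentakis-O-TBS-catechin F6. Coupling with 7 under Pd2(dba)3/PPh3 should give the (2R,3S)-3,5,7,3',4'-pentakis-O-TBS derivative F7 of the target. TBAF/AcOH then comes back to the route at 10.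

Step 7. Air may oxidise the liberated catechol, base may open ring C at C2–O1 and epimerise C2, and the hindered 3-O-silyl ether may cleave incompletely. The fallback is capture and release through a stable ester and sets out from 9. After TBAF/AcOH in THF, Ac2O, pyridine and DMAP are added to the same flask to give the (2R,3S)-pentaacetate of the target, F8, which can be purified in air. Catalytic K2CO3 in degassed MeOH at 0 °C should then release the polyphenol, and the fallback comes back to the route at 10.

Further compounds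
F1 | step 6 | (2R,3S)-3',4'-bis-O-(methoxymethyl)-3,5,7-tris-O-TBS-catechin | COCOc1ccc([C@H]2Oc3cc(O[Si](C)(C)C(C)(C)C)cc(O[Si](C)(C)C(C)(C)C)c3C[C@@H]2O[Si](C)(C)C(C)(C)C)cc1OCOC
F2 | step 6 | (2R,3S)-3',4'-bis-O-(methoxymethyl)-3,5,7-tris-O-TBS derivative of the target | CC(C)=CCC/C(C)=C/Cc1cc([C@H]2Oc3cc(O[Si](C)(C)C(C)(C)C)cc(O[Si](C)(C)C(C)(C)C)c3C[C@@H]2O[Si](C)(C)C(C)(C)C)cc(OCOC)c1OCOC
F3 | step 6 | (2R,3S)-3',4'-bis-O-(methoxymethyl) derivative of the target | CC(C)=CCC/C(C)=C/Cc1cc([C@H]2Oc3cc(O)cc(O)c3C[C@@H]2O)cc(OCOC)c1OCOC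
F4 | step 4 | (2R,3S)-5'-(pinacolboryl)-3',4'-O-diphenylmethylene-3,5,7-tris-O-TBS-catechin | C1(c2ccccc2)(c2ccccc2)Oc2c(B3OC(C)(C)C(C)(C)O3)cc([C@H]3Oc4cc(O[Si](C)(C)C(C)(C)C)cc(O[Si](C)(C)C(C)(C)C)c4C[C@@H]3O[Si](C)(C)C(C)(C)C)cc2O1
F5 | step 4 | (2R,3S)-5'-(pinacolboryl)-3,5,7-tris-O-TBS-catechin | Oc1c(B2OC(C)(C)C(C)(C)O2)cc([C@H]2Oc3cc(O[Si](C)(C)C(C)(C)C)cc(O[Si](C)(C)C(C)(C)C)c3C[C@@H]2O[Si](C)(C)C(C)(C)C)cc1O
F6 | step 4 | (2R,3S)-5'-(pinacolboryl)-3,5,7,3',4'-pentakis-O-TBS-catechin | CC(C)(C)[Si](C)(C)Oc1c(B2OC(C)(C)C(C)(C)O2)cc([C@H]2Oc3cc(O[Si](C)(C)C(C)(C)C)cc(O[Si](C)(C)C(C)(C)C)c3C[C@@H]2O[Si](C)(C)C(C)(C)C)cc1O[Si](C)(C)C(C)(C)C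
F7 | step 4 | (2R,3S)-3,5,7,3',4'-pentakis-O-TBS derivative of the target | CC(C)=CCC/C(C)=C/Cc1cc([C@H]2Oc3cc(O[Si](C)(C)C(C)(C)C)cc(O[Si](C)(C)C(C)(C)C)c3C[C@@H]2O[Si](C)(C)C(C)(C)C)cc(O[Si](C)(C)C(C)(C)C)c1O[Si](C)(C)C(C)(C)C
F8 | step 7 | (2R,3S)-pentaacetate of the target | CC(C)=CCC/C(C)=C/Cc1cc([C@H]2Oc3cc(OC(C)=O)cc(OC(C)=O)c3C[C@@H]2OC(C)=O)cc(OC(C)=O)c1OC(C)=O
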